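**Plan**
- Retrosynthesis: the three MOM ethers and the C2=C3 double bond are taken off first. Ring C is then cut in one stroke at C4a–C4, C4–C3 and O1–C2. Last come the alkenyl C–B bond and the C5'–prenyl bond of ring B.
- Enabling feature: in ring C the carbonyl carbon C4 stands alone between C4a of ring A and C3, which carries ring B. O1 is a ring A phenol oxygen on C8a, next to C4a, so it can close onto C2 once C4 is in place.
- Forward: the ring A iodophenol (two steps from phloroglucinol) and the ring B 1-arylvinyl boronate (five steps from an acetophenone) are made separately. Both aromatic rings are bought; ring C is the only ring formed, from the two fragments and CO. Dehydrogenation and deprotection finish the route.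
- Boron regiochemistry: boron is put on the internal alkene carbon by borylating the enol triflate of a methyl ketone, so ring B must end on C3.
- Stereochemistry: the target has no stereocentre. C3 of the isoflavanone forms as a racemate and becomes sp2 in the dehydrogenation.

Key step: step 8

Assumption: 1-(4-hydroxy-2-methoxyphenyl)ethanone is taken as a purchasable compound, and CO is counted as the third reactant of the ring-forming step.

**Route**

Step 1
Reactants: 1 phloroglucinol
Product: 2 3,5-bis(methoxymethoxy)phenol
Conditions: MOMCl (2.0 equiv), iPr2NEt (2.2 equiv), DMF, 0 °C to rt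
Reagents that add atoms: chloromethyl methyl ether, COCCl
Why: Williamson-type O-alkylation limited to two equivalents, so the bis-ether should be the main component of the statistical mixture; the mono-ether (recycled) and the tris-ether are removed by chromatography.

Step 2
Reactants: 2 3,5-bis(methoxymethoxy)phenol
Product: 3 2-iodo-3,5-bis(methoxymethoxy)phenol
Conditions: NIS (1.0 equiv), CH2Cl2, −20 to 0 °C, dark
Reagents that add atoms: N-iodosuccinimide, O=C1CCC(=O)N1I
Why: Electrophilic aromatic iodination, expected ortho to the free hydroxyl because two equivalent ortho sites compete with one para site wedged between two MOM ethers and the hydroxyl can deliver the reagent by hydrogen bonding; the neutral medium spares the acetals.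

Step 3
Reactants: 4 1-(4-hydroxy-2-methoxyphenyl)ethanone
Product: 5 1-(5-bromo-4-hydroxy-2-methoxyphenyl)ethanone
Conditions: NBS (1.0 equiv), MeCN, 0 °C
Reagents that add atoms: N-bromosuccinimide, O=C1CCC(=O)N1Br
Why: Electrophilic aromatic bromination directed to C5, which is ortho to the hydroxyl, para to the methoxy group and unhindered, whereas C3 lies between two oxygen substituents.

Step 4
Reactants: 5 1-(5-bromo-4-hydroxy-2-methoxyphenyl)ethanone
Product: 6 1-[5-bromo-2-methoxy-4-(methoxymethoxy)phenyl]ethanone
Conditions: MOMCl, iPr2NEt, CH2Cl2, 0 °C to rt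
Reagents that add atoms: chloromethyl methyl ether, COCCl
Why: Williamson-type MOM ether formation on the only phenol, so that the later base, enolate and palladium steps meet no acidic hydroxyl on ring B.

Step 5
Reactants: 6 1-[5-bromo-2-methoxy-4-(methoxymethoxy)phenyl]ethanone, 7 prenylboronic acid pinacol ester
Product: 8 1-[2-methoxy-4-(methoxymethoxy)-5-(3-methylbut-2-enyl)phenyl]ethanone
Conditions: PdCl2(IPent)(3-chloropyridine) (2 mol %; IPent = 1,3-bis[2,6-di(pentan-3-yl)phenyl]imidazol-2-ylidene), KOH (5 M aq), THF, 70 °C
Reagents that add atoms: none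
Why: Suzuki-Miyaura allyl-aryl coupling in which the very bulky carbene ligand should steer reductive elimination to the primary terminus of the allylpalladium intermediate, giving the linear prenyl arene and not the reverse-prenyl isomer, while the electron-rich aryl methyl ketone is a poor acceptor for the allylboronate.

Step 6
Reactants: 8 1-[2-methoxy-4-(methoxymethoxy)-5-(3-methylbut-2-enyl)phenyl]ethanone
Product: 9 1-[2-methoxy-4-(methoxymethoxy)-5-(3-methylbut-2-enyl)phenyl]vinyl trifluoromethanesulfonate
Conditions: KN(SiMe3)2, THF, −78 °C; PhNTf2, −78 to 0 °C; filtration through Et3N-deactivated silica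
Reagents that add atoms: N-phenylbis(trifluoromethanesulfonimide), O=S(=O)(N(c1ccccc1)S(=O)(=O)C(F)(F)F)C(F)(F)F
Why: Enol triflate formation; the methyl group is the only enolisable position, so O-sulfonylation of the potassium enolate should give the 1-arylvinyl triflate, which is kept away from acid because of its electron-rich aryl group.

Step 7
Reactants: 9 1-[2-methoxy-4-(methoxymethoxy)-5-(3-methylbut-2-enyl)phenyl]vinyl trifluoromethanesulfonate, 10 bis(pinacolato)diboron
Product: 11 1-[2-methoxy-4-(methoxymethoxy)-5-(3-methylbut-2-enyl)phenyl]vinylboronic acid pinacol ester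
Conditions: PdCl2(PPh3)2 (3 mol %), PPh3 (6 mol %), KOPh, toluene, 50 °C
Reagents that add atoms: none
Why: Miyaura borylation of an alkenyl triflate under the phenoxide conditions that suppress diene formation; boron replaces the triflate oxygen on the former carbonyl carbon, so the boronate is the internal isomer by construction.

Step 8
Reactants: 3 2-iodo-3,5-bis(methoxymethoxy)phenol, 11 1-[2-methoxy-4-(methoxymethoxy)-5-(3-methylbut-2-enyl)phenyl]vinylboronic acid pinacol ester, 12 carbon monoxide
Product: 14 racemic 2'-methoxy-5,7,4'-tris(methoxymethoxy)-5'-prenylisoflavanone, via hydroxyaryl enone 13 (not isolated)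
Conditions: Pd(OAc)2 (5 mol %), P(1-adamantyl)2(n-Bu) (10 mol %), CO (5 bar), K2CO3 (3 equiv), H2O (5 equiv), anisole, 80 °C
Reagents that add atoms: none
Why: Pd(OAc)2 is reduced in the flask to zerovalent palladium, which inserts into the C-I bond of 3; CO insertion gives the aroyl complex of divalent palladium, and base-assisted transfer of the 1-arylvinyl group from boron followed by reductive elimination delivers enone 13 with the new C4a-C4 and C4-C3 bonds. The ortho phenoxide of 13 then adds to the terminal methylene (oxa-Michael addition), forming O1-C2 and closing ring C in a 6-endo-trig mode. The closest known reaction types are the carbonylative Suzuki-Miyaura coupling of aryl iodides, di-ortho-substituted ones included, with aryl- and alkenylboron reagents to give ketones, and the base-induced cyclisation of 2-aryl-1-(2-hydroxyaryl)propenones to isoflavanones. The C3 stereocentre arises from unbiased protonation of the enolate after ring closure, so 14 should be racemic, which does not matter because C3 becomes sp2 in step 9. The selectivity needed is ketone formation over direct aryl-alkenyl coupling; CO pressure, the electron-rich aryl group on palladium flanked by O- and OMOM (fast migration to CO, slow transmetalation) and the hindered 1,1-disubstituted boronate should secure it. Ring B ends on C3 because boron sits on the internal alkene carbon, and the trisubstituted prenyl alkene should not engage the catalyst.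

Step 9
Reactants: 14 racemic 2'-methoxy-5,7,4'-tris(methoxymethoxy)-5'-prenylisoflavanone
Product: 17 2'-methoxy-5,7,4'-tris(methoxymethoxy)-5'-prenylisoflavone, via 3-phenylselanyl isoflavanone 15 (not isolated), via selenoxide 16 (not isolated)
Conditions: LiN(SiMe3)2, THF, −78 °C; PhSeBr (1.05 equiv), −78 °C; then NaIO4, NaHCO3, THF/MeOH/H2O, 0 °C to rt
Reagents that add atoms: none
Why: Enolate alpha-selenenylation followed by selenoxide syn-elimination; C3 is the only enolisable carbon and C2 carries the only beta-hydrogens, so elimination can only give the C2=C3 bond, and periodate oxidises selenium without epoxidising the prenyl alkene.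

Step 10
Reactants: 17 2'-methoxy-5,7,4'-tris(methoxymethoxy)-5'-prenylisoflavone
Product: 18 Vogelin F
Conditions: HCl (3 M aq), MeOH, 40 °C
Reagents that add atoms: none
Why: Acid-catalysed acetal exchange with methanol removes the three MOM ethers under conditions mild enough that the aryl methyl ether stays and the prenyl group should not cyclise onto the freed 4'-hydroxyl.

**Compound list**

1 | phloroglucinol (benzene-1,3,5-triol) | Oc1cc(O)cc(O)c1 | starting material
2 | 3,5-bis(methoxymethoxy)phenol | COCOc1cc(O)cc(OCOC)c1 | intermediate
3 | 2-iodo-3,5-bis(methoxymethoxy)phenol | Oc1cc(OCOC)cc(OCOC)c1I | intermediate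
4 | 1-(4-hydroxy-2-methoxyphenyl)ethanone | COc1cc(O)ccc1C(C)=O | starting material
5 | 1-(5-bromo-4-hydroxy-2-methoxyphenyl)ethanone | COc1cc(O)c(Br)cc1C(C)=O | intermediate
6 | 1-[5-bromo-2-methoxy-4-(methoxymethoxy)phenyl]ethanone | COc1cc(OCOC)c(Br)cc1C(C)=O | intermediate
7 | prenylboronic acid pinacol ester, 4,4,5,5-tetramethyl-2-(3-methylbut-2-enyl)-1,3,2-dioxaborolane | CC(C)=CCB1OC(C)(C)C(C)(C)O1 | starting material
8 | 1-[2-methoxy-4-(methoxymethoxy)-5-(3-methylbut-2-enyl)phenyl]ethanone | COc1cc(OCOC)c(CC=C(C)C)cc1C(C)=O | intermediate
9 | 1-[2-methoxy-4-(methoxymethoxy)-5-(3-methylbut-2-enyl)phenyl]vinyl trifluoromethanesulfonate | COc1cc(OCOC)c(CC=C(C)C)cc1C(=C)OS(=O)(=O)C(F)(F)F | intermediate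
10 | bis(pinacolato)diboron | CC1(C)OB(OC1(C)C)B1OC(C)(C)C(C)(C)O1 | starting material
11 | 1-[2-methoxy-4-(methoxymethoxy)-5-(3-methylbut-2-enyl)phenyl]vinylboronic acid pinacol ester | C=C(B1OC(C)(C)C(C)(C)O1)c1cc(CC=C(C)C)c(OCOC)cc1OC | intermediate
12 | carbon monoxide | [C-]#[O+] | starting material
13 | 1-[2-hydroxy-4,6-bis(methoxymethoxy)phenyl]-2-[2-methoxy-4-(methoxymethoxy)-5-(3-methylbut-2-enyl)phenyl]prop-2-en-1-one | C=C(C(=O)c1c(O)cc(OCOC)cc1OCOC)c1cc(CC=C(C)C)c(OCOC)cc1OC | intermediate (not isolated)
14 | racemic 2'-methoxy-5,7,4'-tris(methoxymethoxy)-5'-prenylisoflavanone (3-aryl-chroman-4-one, C3 racemic) | COCOc1cc(OC)c(cc1CC=C(C)C)C1COc2cc(OCOC)cc(OCOC)c2C1=O | intermediate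
15 | racemic 3-(phenylselanyl) derivative of 14 (PhSe on C3) | COCOc1cc(OC)c(cc1CC=C(C)C)C1([Se]c3ccccc3)COc2cc(OCOC)cc(OCOC)c2C1=O | intermediate (not isolated)
16 | selenoxide of 15 (diastereomer mixture at selenium, racemic) | COCOc1cc(OC)c(cc1CC=C(C)C)C1([Se](=O)c3ccccc3)COc2cc(OCOC)cc(OCOC)c2C1=O | intermediate (not isolated)
17 | 2'-methoxy-5,7,4'-tris(methoxymethoxy)-5'-prenylisoflavone | COCOc1cc(OC)c(cc1CC=C(C)C)-c1coc2cc(OCOC)cc(OCOC)c2c1=O | intermediate
18 | Vogelin F, 5,7,4'-trihydroxy-2'-methoxy-5'-prenylisoflavone (achiral) | COc1cc(O)c(CC=C(C)C)cc1-c1coc2cc(O)cc(O)c2c1=O | target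

**Totals and risks**

Total steps: 10. Longest linear sequence: 8 steps (4 to 18 through steps 3 to 10); the ring A branch contributes 2 steps before the convergence.

Three steps most likely to fail:

1. Step 8. The aroylpalladium intermediate may be captured by the phenoxide of a second molecule (ester formation), or transmetalation may outrun CO insertion (direct aryl-alkenyl coupling), so that no ketone forms. The fallback gives up carbonylation and forms C4–C3 by a Nozaki-Hiyama-Kishi addition; C4 then comes from an aldehyde. Commercial 2,4,6-trihydroxybenzaldehyde is protected with MOMCl (2 equiv) and iPr2NEt, the chelated hydroxyl staying free, to give 2-hydroxy-4,6-bis(methoxymethoxy)benzaldehyde F1. Alkenyl triflate 9 is added to it with CrCl2 and catalytic NiCl2 in DMF, followed by aqueous NaHCO3 work-up, to give racemic 1-[2-hydroxy-4,6-bis(methoxymethoxy)phenyl]-2-[2-methoxy-4-(methoxymethoxy)-5-(3-methylbut-2-enyl)phenyl]prop-2-en-1-ol F2. MnO2 in CH2Cl2 should oxidise this doubly activated carbinol to enone 13, and K2CO3 in MeOH closes it. The fallback sets out from 9 and returns to the route at 14.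

2. Step 6. The electron-rich 1-arylvinyl triflate may ionise or hydrolyse back to the ketone during formation or purification. The fallback sets out from ketone 8. LiN(iPr)2 and then ClP(O)(OEt)2 at −78 °C give diethyl 1-[2-methoxy-4-(methoxymethoxy)-5-(3-methylbut-2-enyl)phenyl]vinyl phosphate F3. Further LiN(iPr)2 (2.2 equiv, −78 °C to rt) eliminates it to the terminal alkyne 1-ethynyl-2-methoxy-4-(methoxymethoxy)-5-(3-methylbut-2-enyl)benzene F4. Copper-catalysed protoboration with 10 and MeOH (CuCl(SIMes), SIMes = 1,3-dimesitylimidazolidin-2-ylidene, NaOtBu, THF) should put boron on the internal carbon. The fallback returns to the route at 11 and bypasses 9.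

3. Step 2. Iodination may occur para to the free hydroxyl, between the two MOM ethers, or twice. The fallback replaces electrophilic substitution by directed ortho-metalation and sets out from 2. ClC(O)NEt2 and K2CO3 in MeCN give 3,5-bis(methoxymethoxy)phenyl N,N-diethylcarbamate F5. s-BuLi/TMEDA in THF at −78 °C should lithiate the position flanked by the carbamate and a MOM ether, and I2 then gives 2-iodo-3,5-bis(methoxymethoxy)phenyl N,N-diethylcarbamate F6. Reductive carbamate cleavage with Cp2Zr(H)Cl in THF at rt frees the phenol. The fallback returns to the route at 3.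

**Further compounds**

F1 | step 8 | 2-hydroxy-4,6-bis(methoxymethoxy)benzaldehyde | O=Cc1c(O)cc(OCOC)cc1OCOC
F2 | step 8 | racemic 1-[2-hydroxy-4,6-bis(methoxymethoxy)phenyl]-2-[2-methoxy-4-(methoxymethoxy)-5-(3-methylbut-2-enyl)phenyl]prop-2-en-1-ol | C=C(C(O)c1c(O)cc(OCOC)cc1OCOC)c1cc(CC=C(C)C)c(OCOC)cc1OC
F3 | step 6 | diethyl 1-[2-methoxy-4-(methoxymethoxy)-5-(3-methylbut-2-enyl)phenyl]vinyl phosphate | C=C(OP(=O)(OCC)OCC)c1cc(CC=C(C)C)c(OCOC)cc1OC
F4 | step 6 | 1-ethynyl-2-methoxy-4-(methoxymethoxy)-5-(3-methylbut-2-enyl)benzene | C#Cc1cc(CC=C(C)C)c(OCOC)cc1OC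
F5 | step 2 | 3,5-bis(methoxymethoxy)phenyl N,N-diethylcarbamate | CCN(CC)C(=O)Oc1cc(OCOC)cc(OCOC)c1
F6 | step 2 | 2-iodo-3,5-bis(methoxymethoxy)phenyl N,N-diethylcarbamate | CCN(CC)C(=O)Oc1cc(OCOC)cc(OCOC)c1I
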